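**Conventions.** Eudesmane numbering is used for all bicyclic compounds: ring A = C1–C5 and C10, ring B = C5–C10, C11–C13 = side chain on C7, C14 = methyl on C10, C15 = carbon on C4. TBS = tert-butyldimethylsilyl, Tf = trifluoromethanesulfonyl.

**Assumption.** The (S)-configured oxazaborolidine of step 3 is taken to direct diene 4 to the Si face of enone 5, as the α-C–H···O binding model of enone–oxazaborolidinium complexes suggests; if the first adduct proves antipodal, the (R)-catalyst is used and nothing else changes.

## Analysis of the target

Target 25 is a 12,8-seco-eudesmanolide. It is a decalin with an angular methyl (C14) on the quaternary C10, an exocyclic methylene (C15) on C4, a tertiary hydroperoxide on C5, an isobutyrate on C3, an acetate on C8 and a methyl acrylate (C11–C13) on C7. The five stereocentres are 3S, 5S, 7R, 8R and 10R. The C3 ester, the C7 side chain, the C8 acetate and the C10 methyl all lie on the β face, whereas the C5–OOH is α, trans to the angular methyl. The cis C7/C8 pair is the arrangement of an opened cis-fused 8,12-lactone. The sensitive groups are the tertiary allylic hydroperoxide (reduced by phosphines, sulfides and hydrides, cleaved by acid), the acrylate (Michael acceptor) and two different secondary esters that must not be exchanged. The hard points are the quaternary C10, from which every other stereocentre has to be relayed, the differentiation of O3 from O8, and the need to bring in the hydroperoxide last. The 5-OOH/4(15)-ene pair is the ene adduct of oxygen with a 4-methyl-C4=C5 alkene. The strategy rests on ring B: with its C8 oxygen and C7 side chain it is the Diels–Alder adduct of a 2-silyloxy-3-substituted butadiene (4) across the C5=C10 bond of 3-methylcyclohex-2-enone (5). The β-methyl of 5 becomes C14, and its carbonyl carbon becomes C4, where C15 is attached later.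

## Retrosynthetic reasoning

**25 to 24.** The C5–O bond and the C4=C15 alkene are removed together as a Schenck ene retron, leading to the tetrasubstituted C4=C5 alkene 24. The hydroperoxide tolerates almost none of the earlier chemistry, so this cut comes first. The forward step must deliver oxygen to the α face and take hydrogen from C15.

**24 to 21.** The two ester C–O bonds are cut next: isobutyrate to alcohol 23, silyl ether 22 in its place, then acetate to 8-hydroxy ester 21. O8 is acylated first, while O3 is still silylated. This differentiates the two oxygens and removes the hydroxyl that could close back onto the acrylate.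

**21 to 16.** The cis 8-hydroxy acrylate 21 is the opened form of the α-methylene lactone 19 (through carboxylate 20). The lactone locks the C7/C8 cis relationship and activates C11 for the one-carbon extension, so the C11=C13 bond is cut at the lactone stage to give 16.

**16 to 12.** The lactone C–O bond and the C8–H bond are cut to the 8-ketone 14 (through hydroxy ester 15). A hydride delivered from the α face sets 8R, and the resulting alkoxide is cis to the side chain. Ketone 14 is the silyl ether of 13, which is the hydrolysed form of silyl enol ether 12. The C7 configuration is set by equilibration next to this ketone. That is only reliable once C5 is sp2 and ring B is a defined chair, which is why ring A is finished before the enol ether is touched.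

**12 to 6.** The C3–H bond is cut to enone 11, whose reduction sets 3S. The C4–C15 bond is cut to enol triflate 10 and diosphenol 9. Compound 9 arises from the 1,2-dione 8 and the acyloin 7, made by oxygenating C3 of ketone 6. This sequence is chosen because the cycloaddition leaves the ring A carbonyl on C4, while the target needs carbon on C4, oxygen on C3 and a C4=C5 double bond. The diosphenol gives all three with defined regiochemistry.

**6 to 4 and 5.** The C5–C6 and C9–C10 bonds are cut in a Diels–Alder disconnection. It is convergent and forms the quaternary C10 under catalyst control. It delivers O8 as a regiodefined enol ether and carries C11–C12 in with the diene. The forward reaction has to achieve C9-to-C10 regiochemistry and one absolute configuration at C10.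

**4 to 1.** The Si–O bond is cut to enone 3, and the methylene carbon is cut by a Mannich retron to methyl levulinate 1.

## Alternatives that were turned down

**Alternative 1:** Both rings are cut at C4–C5 and C9–C10 back to one chain. In the forward step the open-chain β-keto ester A2 is oxidised by Mn(OAc)3 to the C4 radical. This closes onto C5, the tertiary C10 radical closes onto C9, and Cu(OAc)2 oxidises the acetoxy-substituted C8 radical, giving the trans-fused diketone A1.
- For: two rings, two C–C bonds, the quaternary centre and a ketone already on C3 are formed in one operation by an established reaction class. On the placement of oxygen at C3 this alternative is stronger than the chosen route, which spends four steps moving oxygen from C4 to C3.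
- Against: A1 carries a superfluous ester carbon on C4 that must be excised, and a trans C5–H that must be removed again to reach the C4=C5 alkene. It has two ketones and two methyl esters to tell apart. The absolute configuration can only come from the C7 stereocentre of A2, which needs its own asymmetric synthesis and must relay over three bonds to C10.
- Comparison: more bonds per step, but more corrective steps afterwards and no catalyst control. The chosen route sets C10 directly and arrives with the two ring carbonyls already differentiated (ketone versus silyl enol ether).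

**Alternative 2:** Only C6–C7 is cut. A primary amine converts the C3 ketone of cyclohexenone A4 into the exocyclic dienamine, whose C6 attacks C7 of the tethered 2-(bromomethyl)enoate in an SN2′ reaction to give A3.
- For: A3 already holds the acrylate, the 8β-acetate and the 4-en-3-one, and is three operations from 25. In step economy after the key step this alternative is clearly stronger than the chosen route.
- Against: the difficulty is moved into A4. Its quaternary C10 and its C8 carbinol are remote stereocentres that must each be made selectively and joined. The bromomethyl enoate is a strong alkylating agent for the amine catalyst. The dienamine can also react at C2. The new C7 centre must form cis to the acetate with no obvious control element.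
- Comparison: the chosen route starts from two simple achiral fragments, and relays C7 and C8 from C10 by thermodynamic and steric control.

**Alternative 3:** C5–C10 and C6–C7 are cut. The acyclic trienone A6 undergoes an intramolecular Diels–Alder reaction of its vinyl ketone with the tethered silyloxydiene under a chiral oxazaborolidinium acid, giving A5.
- For: the reaction is intramolecular, so the entropic cost of forming the quaternary C10 is paid by the tether. As a key step it is probably less risky than the intermolecular addition to a β-methyl enone chosen here.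
- Against: A5 lacks C11–C13, and its enol ether is C8=C9, pointing away from C7. The side chain would therefore have to be introduced by regioselective alkylation at C7 with the C4 ketone present. The diene terminus C10 is fully substituted, which disfavours the s-cis conformation. A6 combines a free vinyl ketone with a silyloxydiene in one linear, polymerisable chain that needs a longer synthesis than 4 and 5 together.
- Comparison: the chosen route is convergent, keeps both diene termini unsubstituted, and brings the C7 side chain and a correctly placed C7=C8 enol ether in the cycloaddition itself.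

Key step: step 3

## Route

Step 1
Reactants: 1 methyl levulinate
Product: 3 methyl 3-methylene-4-oxopentanoate, via Mannich base 2 (not isolated)
Conditions: (CH2O)n, PhNHMe·CF3CO2H, THF, reflux
Reagents that add atoms: formaldehyde (as paraformaldehyde), C=O
Why: One-pot Mannich methylenation: acid-mediated enolisation of the methyl ketone prefers the more substituted C3 enol, the iminium adds there, and Mannich base 2 loses N-methylaniline on heating (E1cB) to give the 1,1-disubstituted enone, which is used without storage.

Step 2
Reactants: 3 methyl 3-methylene-4-oxopentanoate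
Product: 4 methyl 4-(tert-butyldimethylsilyloxy)-3-methylenepent-4-enoate (fragment 2)
Conditions: TBSOTf, Et3N, CH2Cl2, 0 °C
Reagents that add atoms: tert-butyldimethylsilyl trifluoromethanesulfonate, CC(C)(C)[Si](C)(C)OS(=O)(=O)C(F)(F)F
Why: Soft enolisation: the silyl triflate activates the ketone and Et3N removes a proton from the methyl group, the only α-carbon that still carries hydrogen, giving the cross-conjugated 2-silyloxydiene; the ester is not enolised under these conditions.

Step 3
Reactants: 4 methyl 4-(tert-butyldimethylsilyloxy)-3-methylenepent-4-enoate (fragment 2); 5 3-methylcyclohex-2-en-1-one (fragment 1)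
Product: 6 methyl (5S,10R)-8-(tert-butyldimethylsilyloxy)-4-oxo-13,15-dinoreudesm-7-en-12-oate (cis-fused adduct)
Conditions: (S)-3,3-diphenyl-1-(o-tolyl)tetrahydro-1H,3H-pyrrolo[1,2-c][1,3,2]oxazaborole (20 mol%), AlBr3 (16 mol%), CH2Cl2, −78 → −20 °C; Et3N quench
Reagents that add atoms: none
Why: Proposed new method: the AlBr3-activated oxazaborolidine is a cationic boron Lewis acid that binds the carbonyl oxygen of 5 (the later C4=O), lowers the LUMO of the C5=C10 bond and blocks one face, and diene 4 then adds suprafacially in an asynchronous [4+2] in which C9, the terminus made nucleophilic by the silyloxy group, bonds first to the β-carbon C10 and C6 follows onto C5. The closest known reaction types are the AlBr3/AlMe3-promoted Diels–Alder additions of 2-silyloxydienes to β-substituted cyclohexenones, which give racemic adducts, and the oxazaborolidinium-catalysed enantioselective Diels–Alder reactions of cyclic enones without a β-substituent; their combination on a β-methyl enone has not been shown. Ring B is closed by the cycloaddition itself; in the stepwise limit this is a Mukaiyama–Michael addition followed by a 6-endo-trig Michael closure of the boron enolate carbon C5 onto C6. C10 (R) is set by the catalyst, which has to direct the diene to the Si face of both enone carbons, and the configuration at C5 (S, hydrogen cis to the methyl) follows from suprafacial addition to the ring alkene and is removed again in step 5. The step needs regioselectivity and enantiofacial selectivity: the first is secured by the 2-silyloxy group, which outweighs the 3-alkyl group of the diene and places O8 and the C4 carbonyl 1,4 to each other, the second by the aryl group of the catalyst shielding one face of the bound enone. Endo/exo selectivity is not an issue because both diene termini are unsubstituted, and the silyl enol ether of 6 emerges regiodefined at C7=C8.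

Step 4
Reactants: 6 methyl (5S,10R)-8-(tert-butyldimethylsilyloxy)-4-oxo-13,15-dinoreudesm-7-en-12-oate
Product: 7 methyl (5S,10R)-8-(tert-butyldimethylsilyloxy)-3-hydroxy-4-oxo-13,15-dinoreudesm-7-en-12-oate (C3 epimers)
Conditions: KN(SiMe3)2, THF, −78 °C; 2-(phenylsulfonyl)-3-phenyloxaziridine, −78 °C; AcOH
Reagents that add atoms: 2-(phenylsulfonyl)-3-phenyloxaziridine, O=S(=O)(c1ccccc1)N1OC1c1ccccc1
Why: Kinetic deprotonation of the cis-decalone occurs at the C3 methylene and not at the hindered ring-fusion carbon C5, and the potassium enolate is hydroxylated by the N-sulfonyloxaziridine (Davis oxidation); the configuration at C3 does not matter because the carbinol is oxidised in step 5.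

Step 5
Reactants: 7 methyl (5S,10R)-8-(tert-butyldimethylsilyloxy)-3-hydroxy-4-oxo-13,15-dinoreudesm-7-en-12-oate
Product: 9 methyl (10R)-8-(tert-butyldimethylsilyloxy)-4-hydroxy-3-oxo-13,15-dinoreudesma-4,7-dien-12-oate (diosphenol), via 3,4-dione 8 (not isolated)
Conditions: Dess–Martin periodinane, pyridine, CH2Cl2, 0 °C → rt
Reagents that add atoms: none
Why: Dess–Martin oxidation of the acyloin gives 1,2-dione 8, which enolises toward the more substituted carbon C5, the preferred tautomer of 3-alkylcyclohexane-1,2-diones; C5 thereby becomes sp2 and the C4=C5 position is fixed, and pyridine buffers the acetic acid so that the silyl enol ether survives.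

Step 6
Reactants: 9 methyl (10R)-8-(tert-butyldimethylsilyloxy)-4-hydroxy-3-oxo-13,15-dinoreudesma-4,7-dien-12-oate
Product: 10 methyl (10R)-8-(tert-butyldimethylsilyloxy)-3-oxo-4-(trifluoromethanesulfonyloxy)-13,15-dinoreudesma-4,7-dien-12-oate
Conditions: PhNTf2, Et3N, DMAP (cat.), CH2Cl2, 0 °C → rt
Reagents that add atoms: N-phenylbis(trifluoromethanesulfonimide), O=S(=O)(N(c1ccccc1)S(=O)(=O)C(F)(F)F)C(F)(F)F
Why: O-Triflation of the acidic diosphenol hydroxyl under a mild amine base; no other position is enolised at this acidity, and the mild triflyl donor leaves the ring B enol ether alone.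

Step 7
Reactants: 10 methyl (10R)-8-(tert-butyldimethylsilyloxy)-3-oxo-4-(trifluoromethanesulfonyloxy)-13,15-dinoreudesma-4,7-dien-12-oate
Product: 11 methyl (10R)-8-(tert-butyldimethylsilyloxy)-3-oxo-13-noreudesma-4,7-dien-12-oate
Conditions: Me4Sn, Pd(PPh3)4 (5 mol%), LiCl, N-methylpyrrolidone, 60 °C
Reagents that add atoms: tetramethylstannane, C[Sn](C)(C)C
Why: Stille coupling of the α-triflyloxy enone: zerovalent palladium inserts into the C4–O bond, a methyl group is transmetalated and reductive elimination attaches C15; the neutral conditions spare the silyl enol ether and the ester.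

Step 8
Reactants: 11 methyl (10R)-8-(tert-butyldimethylsilyloxy)-3-oxo-13-noreudesma-4,7-dien-12-oate
Product: 12 methyl (3S,10R)-8-(tert-butyldimethylsilyloxy)-3-hydroxy-13-noreudesma-4,7-dien-12-oate
Conditions: LiAlH(O-t-Bu)3, THF, −20 → 0 °C
Reagents that add atoms: none
Why: 1,2-Reduction of the β,β-disubstituted enone: the hydride attacks C3 axially from the α face, anti to the angular methyl, and should give the pseudo-equatorial 3β-alcohol (3S), as in reductions of 10-methyl-4-en-3-ones; the ester and the silyl enol ether are inert to this reagent.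

Step 9
Reactants: 12 methyl (3S,10R)-8-(tert-butyldimethylsilyloxy)-3-hydroxy-13-noreudesma-4,7-dien-12-oate
Product: 13 methyl (3S,7R,10R)-3-hydroxy-8-oxo-13-noreudesm-4-en-12-oate
Conditions: n-Bu4NF, AcOH, THF, 0 °C; then K2CO3 (cat.), MeOH, rt
Reagents that add atoms: none
Why: Fluoride cleaves the Si–O bond of the enol ether and the enolate is protonated; K2CO3 in MeOH then equilibrates C7, α to the new ketone, to the epimer with the equatorial β side chain (7R), which is well defined now that C5 is sp2 and ring B is a chair with the C10 methyl axial.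

Step 10
Reactants: 13 methyl (3S,7R,10R)-3-hydroxy-8-oxo-13-noreudesm-4-en-12-oate
Product: 14 methyl (3S,7R,10R)-3-(tert-butyldimethylsilyloxy)-8-oxo-13-noreudesm-4-en-12-oate
Conditions: TBSCl, imidazole, DMF, rt
Reagents that add atoms: tert-butyldimethylsilyl chloride, CC(C)(C)[Si](C)(C)Cl
Why: Standard silylation of the secondary allylic alcohol; the silyl ether withstands the enolate and hydroxide steps that an ester on O3 would not, and keeps O3 apart from O8.

Step 11
Reactants: 14 methyl (3S,7R,10R)-3-(tert-butyldimethylsilyloxy)-8-oxo-13-noreudesm-4-en-12-oate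
Product: 16 (3S,7R,8R,10R)-3-(tert-butyldimethylsilyloxy)-13-noreudesm-4-en-12,8-olide (cis-fused lactone), via hydroxy ester 15 (not isolated)
Conditions: LiBH(s-Bu)3, THF, −78 °C → rt; AcOH
Reagents that add atoms: none
Why: The bulky hydride attacks the C8 ketone equatorially from the α face, opposite the axial C10 methyl, giving the axial 8β-alkoxide (8R); this is cis to the C7 side chain and closes the γ-lactone by acyl substitution with loss of methoxide, while the ester itself is not reduced at −78 °C.

Step 12
Reactants: 16 (3S,7R,8R,10R)-3-(tert-butyldimethylsilyloxy)-13-noreudesm-4-en-12,8-olide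
Product: 19 (3S,7R,8R,10R)-3-(tert-butyldimethylsilyloxy)eudesma-4,11(13)-dien-12,8-olide, via amine 17 (not isolated), via ammonium iodide 18 (not isolated)
Conditions: LiN(i-Pr)2, THF, −78 °C; CH2=NMe2+ I−, −78 °C → rt; MeI, MeOH, rt; NaHCO3 (aq), CH2Cl2
Reagents that add atoms: N,N-dimethylmethyleneiminium iodide, C=[N+](C)C.[I-]
Why: Eschenmoser methylenation: the lactone enolate is aminomethylated at C11, amine 17 is quaternised and ammonium salt 18 eliminates (E1cB) to the exocyclic alkene; C11 becomes sp2, so no stereocentre is created.

Step 13
Reactants: 19 (3S,7R,8R,10R)-3-(tert-butyldimethylsilyloxy)eudesma-4,11(13)-dien-12,8-olide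
Product: 21 methyl (3S,7R,8R,10R)-3-(tert-butyldimethylsilyloxy)-8-hydroxyeudesma-4,11(13)-dien-12-oate, via potassium carboxylate 20 (not isolated)
Conditions: KOH (1.1 equiv), THF/H2O, 0 °C → rt; concentrate; MeI, DMF, 0 °C → rt
Reagents that add atoms: potassium hydroxide, [K+].[OH-]; iodomethane, CI
Why: Saponification of the cis-lactone gives carboxylate 20, which is O-methylated without ever being acidified, so the γ-hydroxy acid cannot relactonise; methanol is avoided so that no methoxide adds to the acrylate.

Step 14
Reactants: 21 methyl (3S,7R,8R,10R)-3-(tert-butyldimethylsilyloxy)-8-hydroxyeudesma-4,11(13)-dien-12-oate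
Product: 22 methyl (3S,7R,8R,10R)-8-acetoxy-3-(tert-butyldimethylsilyloxy)eudesma-4,11(13)-dien-12-oate
Conditions: Ac2O, DMAP, Et3N, CH2Cl2, 0 °C → rt
Reagents that add atoms: acetic anhydride, CC(=O)OC(C)=O
Why: DMAP-catalysed acetylation of the axial 8β-hydroxyl; acylating at once removes the nucleophile that could re-form the lactone.

Step 15
Reactants: 22 methyl (3S,7R,8R,10R)-8-acetoxy-3-(tert-butyldimethylsilyloxy)eudesma-4,11(13)-dien-12-oate
Product: 23 methyl (3S,7R,8R,10R)-8-acetoxy-3-hydroxyeudesma-4,11(13)-dien-12-oate
Conditions: HF·pyridine, pyridine, THF, 0 °C → rt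
Reagents that add atoms: none
Why: Buffered fluoride removes the silyl ether without touching the acetate, the acrylate or the allylic C3–O bond.

Step 16
Reactants: 23 methyl (3S,7R,8R,10R)-8-acetoxy-3-hydroxyeudesma-4,11(13)-dien-12-oate
Product: 24 methyl (3S,7R,8R,10R)-8-acetoxy-3-(2-methylpropanoyloxy)eudesma-4,11(13)-dien-12-oate
Conditions: i-PrCOCl, pyridine, DMAP (cat.), CH2Cl2, 0 °C
Reagents that add atoms: 2-methylpropanoyl chloride, CC(C)C(=O)Cl
Why: Acylation of the unhindered pseudo-equatorial allylic alcohol with the acid chloride; O8 is already acetylated, so no selectivity is required.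

Step 17
Reactants: 24 methyl (3S,7R,8R,10R)-8-acetoxy-3-(2-methylpropanoyloxy)eudesma-4,11(13)-dien-12-oate
Product: 25 methyl (3S,5S,7R,8R,10R)-8-acetoxy-5-hydroperoxy-3-(2-methylpropanoyloxy)eudesma-4(15),11(13)-dien-12-oate (target)
Conditions: O2, hν (visible), 5,10,15,20-tetraphenylporphyrin (cat.), CH2Cl2, −20 → 0 °C
Reagents that add atoms: oxygen (as singlet oxygen), O=O
Why: Schenck ene reaction: singlet oxygen adds to C5 of the electron-rich tetrasubstituted alkene on the α face, opposite the angular methyl and the 3β-ester, and takes a hydrogen from the C15 methyl, which moves the double bond to C4=C15 and sets 5S; the electron-poor acrylate does not react, and the hydroperoxide is isolated without reductive work-up.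

## Compound list

1 | methyl levulinate (methyl 4-oxopentanoate) | COC(=O)CCC(C)=O | starting material
2 | methyl 3-[(N-methylanilino)methyl]-4-oxopentanoate (racemic Mannich base, not isolated) | CC(=O)C(CN(C)c1ccccc1)CC(=O)OC | intermediate
3 | methyl 3-methylene-4-oxopentanoate | CC(=O)C(=C)CC(=O)OC | intermediate
4 | methyl 4-(tert-butyldimethylsilyloxy)-3-methylenepent-4-enoate (fragment 2) | C=C(CC(=O)OC)C(=C)O[Si](C)(C)C(C)(C)C | intermediate
5 | 3-methylcyclohex-2-en-1-one (fragment 1) | CC1=CC(=O)CCC1 | starting material
6 | methyl (5S,10R)-8-(tert-butyldimethylsilyloxy)-4-oxo-13,15-dinoreudesm-7-en-12-oate (cis-fused adduct) | COC(=O)CC1=C(O[Si](C)(C)C(C)(C)C)C[C@@]2(C)CCCC(=O)[C@H]2C1 | intermediate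
7 | methyl (5S,10R)-8-(tert-butyldimethylsilyloxy)-3-hydroxy-4-oxo-13,15-dinoreudesm-7-en-12-oate (both C3 epimers) | COC(=O)CC1=C(O[Si](C)(C)C(C)(C)C)C[C@@]2(C)CCC(O)C(=O)[C@H]2C1 | intermediate
8 | methyl (5S,10R)-8-(tert-butyldimethylsilyloxy)-3,4-dioxo-13,15-dinoreudesm-7-en-12-oate (not isolated) | COC(=O)CC1=C(O[Si](C)(C)C(C)(C)C)C[C@@]2(C)CCC(=O)C(=O)[C@H]2C1 | intermediate
9 | methyl (10R)-8-(tert-butyldimethylsilyloxy)-4-hydroxy-3-oxo-13,15-dinoreudesma-4,7-dien-12-oate (diosphenol) | COC(=O)CC1=C(O[Si](C)(C)C(C)(C)C)C[C@@]2(C)CCC(=O)C(O)=C2C1 | intermediate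
10 | methyl (10R)-8-(tert-butyldimethylsilyloxy)-3-oxo-4-(trifluoromethanesulfonyloxy)-13,15-dinoreudesma-4,7-dien-12-oate | COC(=O)CC1=C(O[Si](C)(C)C(C)(C)C)C[C@@]2(C)CCC(=O)C(OS(=O)(=O)C(F)(F)F)=C2C1 | intermediate
11 | methyl (10R)-8-(tert-butyldimethylsilyloxy)-3-oxo-13-noreudesma-4,7-dien-12-oate | COC(=O)CC1=C(O[Si](C)(C)C(C)(C)C)C[C@@]2(C)CCC(=O)C(C)=C2C1 | intermediate
12 | methyl (3S,10R)-8-(tert-butyldimethylsilyloxy)-3-hydroxy-13-noreudesma-4,7-dien-12-oate | COC(=O)CC1=C(O[Si](C)(C)C(C)(C)C)C[C@@]2(C)CC[C@H](O)C(C)=C2C1 | intermediate
13 | methyl (3S,7R,10R)-3-hydroxy-8-oxo-13-noreudesm-4-en-12-oate | COC(=O)C[C@@H]1C(=O)C[C@@]2(C)CC[C@H](O)C(C)=C2C1 | intermediate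
14 | methyl (3S,7R,10R)-3-(tert-butyldimethylsilyloxy)-8-oxo-13-noreudesm-4-en-12-oate | COC(=O)C[C@@H]1C(=O)C[C@@]2(C)CC[C@H](O[Si](C)(C)C(C)(C)C)C(C)=C2C1 | intermediate
15 | methyl (3S,7R,8R,10R)-3-(tert-butyldimethylsilyloxy)-8-hydroxy-13-noreudesm-4-en-12-oate (as its lithium alkoxide, not isolated) | COC(=O)C[C@H]1CC2=C(C)[C@@H](O[Si](C)(C)C(C)(C)C)CC[C@]2(C)C[C@H]1O | intermediate
16 | (3S,7R,8R,10R)-3-(tert-butyldimethylsilyloxy)-13-noreudesm-4-en-12,8-olide (cis-fused γ-lactone) | O=C1C[C@H]2CC3=C(C)[C@@H](O[Si](C)(C)C(C)(C)C)CC[C@]3(C)C[C@H]2O1 | intermediate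
17 | (3S,7R,8R,10R)-13-(dimethylamino)-3-(tert-butyldimethylsilyloxy)eudesm-4-en-12,8-olide (C11 epimers, not isolated) | CN(C)CC1[C@H]2CC3=C(C)[C@@H](O[Si](C)(C)C(C)(C)C)CC[C@]3(C)C[C@H]2OC1=O | intermediate
18 | trimethylammonium iodide of 17 (not isolated) | C[N+](C)(C)CC1[C@H]2CC3=C(C)[C@@H](O[Si](C)(C)C(C)(C)C)CC[C@]3(C)C[C@H]2OC1=O.[I-] | intermediate
19 | (3S,7R,8R,10R)-3-(tert-butyldimethylsilyloxy)eudesma-4,11(13)-dien-12,8-olide | C=C1[C@H]2CC3=C(C)[C@@H](O[Si](C)(C)C(C)(C)C)CC[C@]3(C)C[C@H]2OC1=O | intermediate
20 | potassium (3S,7R,8R,10R)-3-(tert-butyldimethylsilyloxy)-8-hydroxyeudesma-4,11(13)-dien-12-oate (not isolated) | C=C(C(=O)[O-])[C@H]1CC2=C(C)[C@@H](O[Si](C)(C)C(C)(C)C)CC[C@]2(C)C[C@H]1O.[K+] | intermediate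
21 | methyl (3S,7R,8R,10R)-3-(tert-butyldimethylsilyloxy)-8-hydroxyeudesma-4,11(13)-dien-12-oate | C=C(C(=O)OC)[C@H]1CC2=C(C)[C@@H](O[Si](C)(C)C(C)(C)C)CC[C@]2(C)C[C@H]1O | intermediate
22 | methyl (3S,7R,8R,10R)-8-acetoxy-3-(tert-butyldimethylsilyloxy)eudesma-4,11(13)-dien-12-oate | C=C(C(=O)OC)[C@H]1CC2=C(C)[C@@H](O[Si](C)(C)C(C)(C)C)CC[C@]2(C)C[C@H]1OC(C)=O | intermediate
23 | methyl (3S,7R,8R,10R)-8-acetoxy-3-hydroxyeudesma-4,11(13)-dien-12-oate | C=C(C(=O)OC)[C@H]1CC2=C(C)[C@@H](O)CC[C@]2(C)C[C@H]1OC(C)=O | intermediate
24 | methyl (3S,7R,8R,10R)-8-acetoxy-3-(2-methylpropanoyloxy)eudesma-4,11(13)-dien-12-oate | C=C(C(=O)OC)[C@H]1CC2=C(C)[C@@H](OC(=O)C(C)C)CC[C@]2(C)C[C@H]1OC(C)=O | intermediate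
25 | methyl (3S,5S,7R,8R,10R)-8-acetoxy-5-hydroperoxy-3-(2-methylpropanoyloxy)eudesma-4(15),11(13)-dien-12-oate (CNP0244758.1) | C=C(C(=O)OC)[C@H]1C[C@@]2(OO)C(=C)[C@@H](OC(=O)C(C)C)CC[C@]2(C)C[C@H]1OC(C)=O | target

## Step count and least certain steps

Total: 17 steps. Longest linear sequence: 17 steps (1 to 25); fragment 1 (5) is commercial and enters at step 3.

**Step 3 (key step).** The β-methyl enone is a poor dienophile, so the cycloaddition may be slow. The reaction may stall after the first C–C bond, at the open-chain Michael stage. The silyl enol ether may be lost to protodesilylation, and the ester of the diene may compete for the Lewis acid. The β-methyl group may also disturb the binding geometry, so that facial selectivity is low.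
Fallback (known chemistry): 4 and 5 are combined with the achiral AlBr3/AlMe3 mixed Lewis acid in toluene/CH2Cl2 to give the racemic adduct F1. Lithiated (S)-N,S-dimethyl-S-phenylsulfoximine (n-BuLi, THF, −78 °C) is added to its C4 ketone. The two diastereomeric adducts are separated by chromatography: the β-hydroxysulfoximine F2 from the (5S,10R) ketone and its diastereomer F3 from the mirror-image ketone. Heating F2 in toluene reverses the addition and returns to the route at 6.

**Step 17.** Singlet oxygen may take the pseudo-axial hydrogen on C3 instead of a C15 hydrogen, which would give an enol ester. It may also attack the β face, and the product may undergo acid-induced Hock cleavage during isolation.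
Fallback: starting from 24, the alkene is epoxidised on the α face (m-chloroperbenzoic acid, NaHCO3, CH2Cl2) to the 4α,5α-epoxide F4. This is isomerised with TMSOTf and DBU, by anti-elimination of a C15 proton, and the silyl ether is hydrolysed to give the tertiary allylic alcohol F5. The hydroxyl is then exchanged for hydroperoxide with 50% H2O2 and a catalytic amount of H2SO4 in Et2O at 0 °C, which returns to 25.

**Step 13.** Hydroxide may add to the exocyclic methylene of the lactone, and the hydroxy ester may close back to the lactone during methylation or isolation.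
Fallback: the sequence sets out from amine 17, isolated for this purpose after the aminomethylation of step 12. It is saponified with KOH to the amino carboxylate F6, which has no Michael acceptor. Excess MeI with K2CO3 in DMF methylates the carboxylate and quaternises the amine, giving the ammonium ester F7. This loses trimethylamine on gentle warming with the carbonate, and the route is rejoined at 21.

**Step 1.** The iminium may add at the methyl group (C5) instead of C3, or twice. The α-methylene ketone may isomerise to the conjugated enoate or dimerise on standing.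
Fallback: 1 is converted with TMSCl, NaI and Et3N in MeCN into the internal silyl enol ether F8, which fixes the site of reaction. CH2=NMe2+ I− then gives the Mannich base F9, and MeI gives its methiodide F10. Elimination with NaHCO3 returns to 3.

**Step 4.** The base may deprotonate the β,γ-unsaturated ester or the ring-fusion carbon in competition with C3, which would hydroxylate the wrong carbon.
Fallback: 6 is condensed with t-BuOCH(NMe2)2 in toluene at 80 °C, which reacts only at the ketone α-methylene, to give the enaminone F11. Oxidative cleavage of its C=C bond with NaIO4 in THF/H2O gives dione 8, which enolises, and the route is rejoined at 9.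

## Further compounds

F1 | step 3 | racemic cis-fused adduct (6 and its mirror image) | COC(=O)CC1=C(O[Si](C)(C)C(C)(C)C)C[C@@]2(C)CCCC(=O)[C@H]2C1.COC(=O)CC1=C(O[Si](C)(C)C(C)(C)C)C[C@]2(C)CCCC(=O)[C@@H]2C1
F2 | step 3 | β-hydroxysulfoximine from the (5S,10R) ketone and the (S)-sulfoximine (C4 configuration not assigned) | COC(=O)CC1=C(O[Si](C)(C)C(C)(C)C)C[C@@]2(C)CCCC(O)(C[S@@](=O)(=NC)c3ccccc3)[C@H]2C1
F3 | step 3 | β-hydroxysulfoximine from the (5R,10S) ketone and the (S)-sulfoximine (C4 configuration not assigned) | COC(=O)CC1=C(O[Si](C)(C)C(C)(C)C)C[C@]2(C)CCCC(O)(C[S@@](=O)(=NC)c3ccccc3)[C@@H]2C1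
F4 | step 17 | methyl 8β-acetoxy-4α,5α-epoxy-3β-(2-methylpropanoyloxy)eudesm-11(13)-en-12-oate | C=C(C(=O)OC)[C@H]1C[C@@]2(O3)[C@@]3(C)[C@@H](OC(=O)C(C)C)CC[C@]2(C)C[C@H]1OC(C)=O
F5 | step 17 | methyl 8β-acetoxy-5α-hydroxy-3β-(2-methylpropanoyloxy)eudesma-4(15),11(13)-dien-12-oate | C=C(C(=O)OC)[C@H]1C[C@@]2(O)C(=C)[C@@H](OC(=O)C(C)C)CC[C@]2(C)C[C@H]1OC(C)=O
F6 | step 13 | potassium 13-(dimethylamino)-8β-hydroxy-3β-(tert-butyldimethylsilyloxy)eudesm-4-en-12-oate (C11 epimers) | CN(C)CC(C(=O)[O-])[C@H]1CC2=C(C)[C@@H](O[Si](C)(C)C(C)(C)C)CC[C@]2(C)C[C@H]1O.[K+]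
F7 | step 13 | methyl 8β-hydroxy-3β-(tert-butyldimethylsilyloxy)-13-(trimethylammonio)eudesm-4-en-12-oate iodide (C11 epimers) | C[N+](C)(C)CC(C(=O)OC)[C@H]1CC2=C(C)[C@@H](O[Si](C)(C)C(C)(C)C)CC[C@]2(C)C[C@H]1O.[I-]
F8 | step 1 | methyl (Z)-4-(trimethylsilyloxy)pent-3-enoate | C/C(O[Si](C)(C)C)=C/CC(=O)OC
F9 | step 1 | methyl 3-[(dimethylamino)methyl]-4-oxopentanoate (racemic) | CC(=O)C(CN(C)C)CC(=O)OC
F10 | step 1 | methyl 4-oxo-3-[(trimethylammonio)methyl]pentanoate iodide (racemic) | CC(=O)C(C[N+](C)(C)C)CC(=O)OC.[I-]
F11 | step 4 | methyl (5S,10R)-8-(tert-butyldimethylsilyloxy)-3-[(E)-(dimethylamino)methylene]-4-oxo-13,15-dinoreudesm-7-en-12-oate | COC(=O)CC1=C(O[Si](C)(C)C(C)(C)C)C[C@@]2(C)CC/C(=C\N(C)C)C(=O)[C@H]2C1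
A1 | alternative 1 | trans-fused 3,8-diketone with C4 methyl and ester, C10 methyl and C7 acetic ester side chain | COC(=O)C[C@H]1C[C@H]2[C@@](C)(C(=O)OC)C(=O)CC[C@]2(C)CC1=O
A2 | alternative 1 | acyclic β-keto ester with (E)-C5=C10 alkene and C8 enol acetate terminus | COC(=O)C(C)C(=O)CC/C(C)=C/C[C@H](CC(=O)OC)C(=C)OC(C)=O
A3 | alternative 2 | methyl 8β-acetoxy-3-oxoeudesma-4,11(13)-dien-12-oate | C=C(C(=O)OC)[C@H]1CC2=C(C)C(=O)CC[C@]2(C)C[C@H]1OC(C)=O
A4 | alternative 2 | 2,3,4-trimethylcyclohex-2-enone carrying on C4 the (Z)-2-acetoxy-4-(bromomethyl)-4-(methoxycarbonyl)but-3-enyl chain | O=C1CC[C@](C)(C[C@@H](OC(C)=O)/C=C(\CBr)C(=O)OC)C(C)=C1C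
A5 | alternative 3 | cis-fused bicyclic C4 ketone with C8=C9 silyl enol ether and C10 methyl | C1C[C@@H]2C(=O)CCC[C@]2(C)C=C1O[Si](C)(C)C(C)(C)C
A6 | alternative 3 | (E)-9-(tert-butyldimethylsilyloxy)-7-methyldeca-1,7,9-trien-3-one | C=CC(=O)CCC/C(C)=C/C(=C)O[Si](C)(C)C(C)(C)C
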